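## Retrosynthetic overview
- **Step 9 disconnection:** the target (12) comes from the vinyl dioxane 11 by ozonolysis in MeOH with Criegee trapping, which turns the vinyl group into CO2Me with the α-stereocentre untouched.
- **Key bold step (Step 8):** the quaternary peroxy-stereocentre C3 is set by axial methylation of a cyclic peroxycarbenium ion (from peroxyketal 10), rather than by a cyclisation such as oxa-Michael or hydroperoxide–alkene closure. The ring's C6 substituent controls the face of attack.
- **Dioxane ring closure:** the 1,2-dioxane ring closes in Step 6 by hydroperoxide SN2 at the C6 mesylate (inversion), using H2O2 and the γ-ketone.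
- **Cα/C6 stereochemistry:** an asymmetric (E)-crotylboration of ketoaldehyde 5 sets Cα and C6 in one step.
- **Ring origin:** the cyclohexenone ring comes from commercial dihydro-β-ionone, with C4-oxidation in Step 2.

**Assumptions:** the SMILES gives the natural absolute configuration. The target's ring relationship is C3-chain trans to the C6 side chain, with Me axial. Dihydro-β-ionone, allyl bromide, trans-2-butene and (+)-α-pinene-derived Ipc2BOMe are commercial.

## Route

**Step 1**
Reactants: 1 dihydro-β-ionone; 2 allyl bromide
Product: 3 1-(2,6,6-trimethylcyclohex-1-en-1-yl)hept-6-en-3-one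
Conditions: LDA, THF, –78 °C; then 2, DMPU, –78 → 0 °C
Reagents that add atoms: allyl bromide (2), C=CCBr
Why: Kinetic enolate alkylation; LDA deprotonates the methyl side of the methyl ketone selectively, and no stereocentre is formed.

**Step 2**
Reactants: 3
Product: 4 2,4,4-trimethyl-3-(3-oxohept-6-en-1-yl)cyclohex-2-en-1-one
Conditions: CrO3, 3,5-dimethylpyrazole, CH2Cl2, –20 °C
Reagents that add atoms: chromium trioxide, O=[Cr](=O)=O
Why: Salmond-type allylic oxidation of the ring CH2 next to the tetrasubstituted alkene, as in β-ionone → 4-oxo-β-ionone, gives the 3-oxo-cyclogeranyl enone.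

**Step 3**
Reactants: 4
Product: 5 4-oxo-6-(2,6,6-trimethyl-3-oxocyclohex-1-en-1-yl)hexanal
Conditions: O3 (1 equiv), CH2Cl2, –78 °C; then Me2S, –78 °C → rt
Reagents that add atoms: ozone, [O-][O+]=O
Why: Ozonolysis; the monosubstituted terminal alkene reacts far faster than the hindered, electron-poor tetrasubstituted enone, and Me2S reduces the ozonide to the aldehyde.

**Step 4**
Reactants: 5; 6 (E)-crotyl-diisopinocampheylborane, generated in situ from (–)-Ipc2B-OMe [from (+)-α-pinene], (E)-crotylpotassium and BF3·OEt2
Product: 7 3-[(6R,7S)-6-hydroxy-7-methyl-3-oxonon-8-en-1-yl]-2,4,4-trimethylcyclohex-2-en-1-one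
Conditions: 6, THF, –78 °C; then pH 7 buffer, 30% H2O2, 0 °C → rt
Reagents that add atoms: none other than reactant 6, C/C=C/CB(C1CC2CC(C1C)C2(C)C)C1CC2CC(C1C)C2(C)C
Why: Brown asymmetric crotylboration through a chair Zimmerman–Traxler transition state; the E-reagent gives the anti relationship between Me and OH, and the pinene-derived reagent delivers the Si face of the aldehyde, giving (6R,7S). The ketone and enone are untouched at –78 °C, and the buffered peroxide workup avoids enone epoxidation.

**Step 5**
Reactants: 7
Product: 8 (6R,7S)-7-methyl-3-oxo-1-(2,6,6-trimethyl-3-oxocyclohex-1-en-1-yl)non-8-en-6-yl methanesulfonate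
Conditions: MsCl, Et3N, CH2Cl2, –20 → 0 °C; use crude
Reagents that add atoms: methanesulfonyl chloride, CS(=O)(=O)Cl
Why: Activation of the secondary alcohol as a leaving group with retention of configuration; the ketone and alkene are inert.

**Step 6**
Reactants: 8
Product: 9 (3S)-3-[(2S)-but-3-en-2-yl]-6-hydroxy-6-[2-(2,6,6-trimethyl-3-oxocyclohex-1-en-1-yl)ethyl]-1,2-dioxane (C6 epimeric peroxyhemiketals)
Conditions: 50% aq. H2O2 (10 equiv), K2CO3, THF/MeOH 1:1, 0 → 23 °C
Reagents that add atoms: hydrogen peroxide, OO
Why: Williams-type peroxide alkylation by SN2 of HOO⁻ (or the ketone perhydrate OOH in a 6-exo closure) at the secondary mesylate inverts C6 from R to S, and the resulting δ-hydroperoxy ketone closes spontaneously to the cyclic peroxyhemiketal.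

**Step 7**
Reactants: 9
Product: 10 (3S)-3-[(2S)-but-3-en-2-yl]-6-methoxy-6-[2-(2,6,6-trimethyl-3-oxocyclohex-1-en-1-yl)ethyl]-1,2-dioxane (C6 epimeric peroxyketals)
Conditions: MeOH, HC(OMe)3, PPTS (cat.), CH2Cl2, 23 °C
Reagents that add atoms: methanol, CO
Why: Acid-catalysed peroxyketalisation; trimethyl orthoformate removes water, and the anomeric mixture is irrelevant because the next step passes through a planar cation.

**Step 8**
Reactants: 10
Product: 11 (3S,6R)-3-[(2S)-but-3-en-2-yl]-6-methyl-6-[2-(2,6,6-trimethyl-3-oxocyclohex-1-en-1-yl)ethyl]-1,2-dioxane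
Conditions: AlMe3 (3 equiv), CH2Cl2, –78 → –30 °C
Reagents that add atoms: trimethylaluminium, C[Al](C)C
Why: Proposed new method: AlMe3 ionises the peroxyketal OMe to a 1,2-dioxan-3-ylium (peroxycarbenium) ion, which adopts a half-chair with the C6 side chain pseudo-equatorial, and methyl transfers along the axial (chair-forming) trajectory, so Me ends up axial and the CH2CH2Ar chain equatorial, trans to the C6 side chain, which is the (6R)-quaternary centre of the target; the closest known chemistry is Lewis-acid substitution of peroxyacetals and peroxyketals by allylsilanes (Dussault) and Reetz/Me3Al geminal methylation of ketals, and the enone is shielded by its α-methyl and β-quaternary neighbour.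

**Step 9**
Reactants: 11
Product: 12 methyl (2R)-2-[(3S,6R)-6-methyl-6-[2-(2,6,6-trimethyl-3-oxocyclohex-1-en-1-yl)ethyl]-1,2-dioxan-3-yl]propanoate (methyl diacarnoate A)
Conditions: O3, CH2Cl2/MeOH 4:1, –78 °C; then Ac2O, Et3N, DMAP (cat.), 0 °C
Reagents that add atoms: ozone, [O-][O+]=O; methanol, CO
Why: Oxidative ozonolysis with Criegee trapping by MeOH gives the α-methoxy hydroperoxide, and Ac2O/Et3N converts it directly to the methyl ester without passing through an epimerisable aldehyde, so Cα is retained; the dialkyl peroxide and the hindered enone survive.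

## Compound list
1 | dihydro-β-ionone | CC(=O)CCC1=C(C)CCCC1(C)C | starting material
2 | allyl bromide | C=CCBr | starting material
3 | 1-(2,6,6-trimethylcyclohex-1-en-1-yl)hept-6-en-3-one | C=CCCC(=O)CCC1=C(C)CCCC1(C)C | intermediate
4 | 2,4,4-trimethyl-3-(3-oxohept-6-en-1-yl)cyclohex-2-en-1-one | C=CCCC(=O)CCC1=C(C)C(=O)CCC1(C)C | intermediate
5 | 4-oxo-6-(2,6,6-trimethyl-3-oxocyclohex-1-en-1-yl)hexanal | O=CCCC(=O)CCC1=C(C)C(=O)CCC1(C)C | intermediate
6 | (E)-crotyl-diisopinocampheylborane (from (+)-α-pinene; Ipc stereo omitted) | C/C=C/CB(C1CC2CC(C1C)C2(C)C)C1CC2CC(C1C)C2(C)C | starting material (reagent)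
7 | 3-[(6R,7S)-6-hydroxy-7-methyl-3-oxonon-8-en-1-yl]-2,4,4-trimethylcyclohex-2-en-1-one | C=C[C@H](C)[C@H](O)CCC(=O)CCC1=C(C)C(=O)CCC1(C)C | intermediate
8 | (6R,7S)-7-methyl-3-oxo-1-(2,6,6-trimethyl-3-oxocyclohex-1-en-1-yl)non-8-en-6-yl methanesulfonate | C=C[C@H](C)[C@H](OS(C)(=O)=O)CCC(=O)CCC1=C(C)C(=O)CCC1(C)C | intermediate
9 | cyclic peroxyhemiketal (C6 epimers) | C=C[C@H](C)[C@@H]1CCC(O)(CCC2=C(C)C(=O)CCC2(C)C)OO1 | intermediate
10 | cyclic methyl peroxyketal (C6 epimers) | C=C[C@H](C)[C@@H]1CCC(OC)(CCC2=C(C)C(=O)CCC2(C)C)OO1 | intermediate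
11 | (3S,6R)-3-[(2S)-but-3-en-2-yl]-6-methyl-6-[2-(2,6,6-trimethyl-3-oxocyclohex-1-en-1-yl)ethyl]-1,2-dioxane | C=C[C@H](C)[C@@H]1CC[C@@](C)(CCC2=C(C)C(=O)CCC2(C)C)OO1 | intermediate
12 | methyl diacarnoate A | COC(=O)[C@H](C)[C@@H]1CC[C@@](C)(CCC2=C(C)C(=O)CCC2(C)C)OO1 | target

## Totals
Total steps: 9. Longest linear sequence: 9 steps, from 1.

## Three steps most likely to fail
1. **Step 8 (peroxycarbenium methylation).** AlMe3 may attack the O–O bond, or the diastereoselectivity may be poor.
   Fallback: a different route to C3. Wittig-methylenate the ketone to the 1,1-disubstituted alkene, then close the dioxane by a Co-HAT radical-polar-crossover Markovnikov hydroperoxide cyclisation (Shigehisa type), and separate the diastereomers.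
2. **Step 6 (SN2 peroxidation at a β-branched secondary mesylate).** E2 elimination or participation by the γ-ketone oxygen can compete.
   Fallback: a different bond-forming logic. Use an HWE reaction on 5 to make the (E)-2-methylenoate, then form the ketone-derived hydroperoxyhemiketal and close by intramolecular oxa-Michael with a chiral bifunctional amine–squaramide catalyst, setting C6 and Cα in the cyclisation and separating diastereomers.
3. **Step 2 (chemoselective allylic oxidation with a terminal alkene present).** Over-oxidation or oxidation at the wrong allylic site is possible.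
   Fallback: oxidise at a saturated, robust stage. Run a haloform reaction on 1 to give 3-(2,6,6-trimethylcyclohexenyl)propanoic acid, oxidise its methyl ester at ring C4, convert it to the Weinreb amide, and add 3-butenylmagnesium bromide to reach 4.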